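**Assumptions.** The target is planar and has no stereogenic element, so "single enantiomer" is read as the single constitutional isomer drawn and no step needs stereocontrol. Simple reagents (NIS, Ac2O, BnBr, the Ohira–Bestmann reagent, CO, ICl, MeOH, H2) are not numbered and are listed under "Reagents that add atoms".

## Structural features

The target is a flavone (2-aryl-4H-chromen-4-one): a benzo A ring (C4a–C8a) fused to a pyran-4-one C ring (O1, C2, C3, C4), with a 2,3-dihydroxyphenyl B ring on C2. The A ring carries oxygen on four carbons in a 1,2,3,5 pattern, and each oxygen has a different role: O1 at C8a, OMe at C8 and C7, and a free, hydrogen-bonded OH at C5; only C6 bears hydrogen. C3 of the pyranone carries a methoxy group, so C2=C3 is a tetrasubstituted enol ether between the crowded B ring (2'-OH ortho to the biaryl-type bond) and the C4 carbonyl. There is no stereocentre. Fragile points are the free catechol (oxidation), the pyranone towards nucleophilic base at C2 (ring opening and ring contraction), and the 5-hydroxy-7,8-dioxygenated A ring under strong acid (Wessely–Moser isomerisation to the 5,6,7 pattern). The real difficulty is regiochemical: telling apart the two oxygens that flank C4a (O5 free, O1 in the ring) so that the 5,7,8 and not the 5,6,7 pattern results, and placing oxygen on C3. The key step exploits the fact that C4a sits between O5 and the C8a oxygen. If O5 is acylated and the C8a oxygen is a methyl ether, only the ether oxygen can close the ring, and the A ring maps onto 3,4,5-trimethoxyphenol: its OH becomes 5-OH, its C3 methoxy oxygen becomes O1, and its C4 and C5 methoxy groups become 8-OMe and 7-OMe.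

## Logic of the disconnections

**12 to 11.** The two benzyl–oxygen bonds on the B-ring catechol are cut last. The catechol is the most oxidation-prone part of 12 and should be free for one step only. The forward step must remove two benzyl groups without reducing C2=C3 or C4=O.

**11 to 9 (through 10).** The C3–OMe bond is cut and C3 receives iodine instead; the O5 hydrogen is exchanged for acetyl. This reduces the C3 substituent to the atom that the key step installs for free. The forward step must form a C(sp2)–O bond with methanol on an α-iodo enone without opening the pyranone. The acetate is meant to fall in the same flask, so that the 5-phenoxide 10 carries the ring through the basic coupling.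

**9 to 7 (key disconnection).** The O1–C2 and C3–I bonds are cut and a methyl group is put back on the oxygen that was O1. In one sentence: the pyranone is closed by an iodonium-triggered, demethylative 6-endo attack of an aryl methyl ether oxygen of 7 on its alkyne. That sentence does not describe the diketone cyclodehydration or chalcone oxidation that would be drawn first. The gain is large: the bicyclic core becomes an open diaryl alkynone, and the O1/O5 question becomes simply which oxygen carries methyl and which acetyl. The forward step needs three selectivities: methyl ether oxygen over all other oxygens, 6-endo over 5-exo, and alkyne over arene C–H.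

**7 to 3 + 6 + carbon monoxide.** The C4–C4a and C4–C3 bonds are cut, so the carbonyl carbon comes from CO and the core is assembled from three components. Neither half then needs a preformed acyl group. The forward step must let CO insertion outrun direct alkynylation at a di-ortho-substituted aryl iodide, with a base that does not touch the acetate.

**3 to 2 to 1.** The O–acetyl bond and then the C–I bond are cut. In 1 the two positions ortho to OH are equivalent, so iodination has one possible outcome and the whole A-ring pattern is fixed by a commercial phenol. The forward demand is mono-iodination of a very electron-rich ring.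

**6 to 5 to 4.** The terminal alkyne carbon is removed (one-carbon homologation of an aldehyde) and then the two benzyl ethers. This leads back to a commercial catechol aldehyde; the forward steps are routine.

## Other disconnections considered

**Alternative 1: (first to mind) acyl transfer and cyclodehydration.** Cut O1–C2 and C2–C3. The forward key step is a Baker–Venkataraman sequence: 1-(2-hydroxy-3,4,6-trimethoxyphenyl)-2-methoxyethan-1-one A1 is O-acylated with 2,3-bis(benzyloxy)benzoyl chloride A2, rearranged to diketone A3 and cyclodehydrated to the 3,5,7,8-tetramethoxyflavone A4.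
- A1 would have to come from acylation of 1,2,3,5-tetramethoxybenzene followed by cleavage of one of two different ortho methoxy groups. The 5,7,8 versus 5,6,7 question is therefore moved to an earlier and less controllable step.
- A4 still needs its 5-O-methyl removed by a Lewis acid in the presence of the 3-OMe, which flanks the same carbonyl, and of two benzyl ethers.
- The chalcone/Algar–Flynn–Oyamada variant shares both problems and adds the known tendency of 6'-oxygenated chalcones to close to aurones.
- The chosen route lets the ring closure itself differentiate the oxygens, and is no longer.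

**Alternative 2: three-component carbonylative annulation with a phenol nucleophile.** Cut C4–C4a, C3–C4 and O1–C2. The forward key step couples 3-(benzyloxy)-2-iodo-5,6-dimethoxyphenol A5, CO and alkyne 6 under palladium to flavone A6.
- A5 is not available regioselectively: iodination of its parent phenol has two doubly activated sites, and the parent phenol itself needs the same oxygen differentiation.
- A phenoxide can close either 5-exo (aurone) or 6-endo (flavone).
- A6 lacks oxygen at C3, so an oxidation of an electron-rich enol ether and a methylation would follow.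
- The chosen route keeps the three-component ketone assembly but uses the methyl ether oxygen to define regiochemistry and the iodonium to functionalise C3 in the ring-closing event.

**Alternative 3: biomimetic late C8 oxygenation.** Cut C8–O, as in the presumed biosynthesis (8-hydroxylation, then O-methylation). The forward key step is an Elbs persulfate oxidation of 5-hydroxy-3,7-dimethoxyflavone A7, para to the 5-OH, giving the 5,8-dihydroxy compound A8; the non-chelated 8-OH would then be methylated.
- The step forms only one C–O bond; the flavonol core of A7 must still be built by the conventional sequence of Alternative 1.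
- Persulfate oxidation needs aqueous alkali, which is hard on a 3-methoxyflavone, and passes through an aryl sulfate that must be hydrolysed in acid.
- Radical oxidation is not expected to discriminate well between the A ring and the electron-rich B ring.
- The route would be longer and would place its riskiest step late.

Key step: step 6

## Route

**Step 1**
Reactants: 1 3,4,5-trimethoxyphenol
Product: 2 2-iodo-3,4,5-trimethoxyphenol
Conditions: NIS (1.0 equiv), MeCN, 0 °C, dark
Reagents that add atoms: N-iodosuccinimide, O=C1CCC(=O)N1I
Why: Electrophilic aromatic iodination ortho to the phenol; the only two free positions are equivalent, so one regioisomer is possible, and the first iodine deactivates and hinders the ring against a second.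

**Step 2**
Reactants: 2 2-iodo-3,4,5-trimethoxyphenol
Product: 3 2-iodo-3,4,5-trimethoxyphenyl acetate
Conditions: Ac2O, pyridine, DMAP (cat.), CH2Cl2, 0 °C to rt
Reagents that add atoms: acetic anhydride, CC(=O)OC(C)=O
Why: O-Acylation of a phenol; the acetate makes the future O5 non-nucleophilic for steps 5 and 6 and is removed without a separate step in step 7.

**Step 3**
Reactants: 4 2,3-dihydroxybenzaldehyde
Product: 5 2,3-bis(benzyloxy)benzaldehyde
Conditions: BnBr (2.3 equiv), K2CO3, DMF, 60 °C
Reagents that add atoms: benzyl bromide, BrCc1ccccc1
Why: Williamson ether synthesis on both phenols; benzyl ethers are stable to base, Pd/Cu, ICl at low temperature and Cu/methoxide, and fall together in the last step.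

**Step 4**
Reactants: 5 2,3-bis(benzyloxy)benzaldehyde
Product: 6 1,2-bis(benzyloxy)-3-ethynylbenzene
Conditions: dimethyl (1-diazo-2-oxopropyl)phosphonate, K2CO3, MeOH, 0 °C to rt
Reagents that add atoms: Ohira–Bestmann reagent, CC(=O)C(=[N+]=[N-])P(=O)(OC)OC
Why: Seyferth–Gilbert homologation in the Ohira–Bestmann variant turns the aldehyde into the terminal alkyne with one added carbon; carbonate in methanol leaves the benzyl ethers alone.

**Step 5**
Reactants: 3 2-iodo-3,4,5-trimethoxyphenyl acetate; 6 1,2-bis(benzyloxy)-3-ethynylbenzene
Product: 7 2-{3-[2,3-bis(benzyloxy)phenyl]prop-2-ynoyl}-3,4,5-trimethoxyphenyl acetate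
Conditions: PdCl2(PPh3)2 (5 mol %), CuI (5 mol %), Et3N, CO (1 atm), THF, rt to 45 °C
Reagents that add atoms: carbon monoxide, [C-]#[O+]
Why: Carbonylative Sonogashira coupling; after oxidative addition the electron-rich, crowded aryl group should migrate onto CO faster than it accepts the copper acetylide, and Et3N is not nucleophilic enough to cleave the acetate.

**Step 6**
Reactants: 7 2-{3-[2,3-bis(benzyloxy)phenyl]prop-2-ynoyl}-3,4,5-trimethoxyphenyl acetate
Product: 9 2-[2,3-bis(benzyloxy)phenyl]-3-iodo-7,8-dimethoxy-4-oxo-4H-chromen-5-yl acetate, via O-methylchromenylium chloride 8 (not isolated)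
Conditions: ICl (1.1 equiv), CH2Cl2, −78 °C; aq. Na2S2O3
Reagents that add atoms: iodine monochloride, ICl
Why: Electrophilic iodocyclisation of a 2-methoxyaryl alkynone to a 3-iodochromone, a known ICl-induced demethylative annulation, is applied to 7. I+ engages the alkyne at its α-carbon, the nucleophilic end of the ynone, and leaves positive character on the β-carbon, which is benzylic to the B ring. The lone pair of the methoxy oxygen that flanks the ketone attacks that β-carbon anti to iodine and closes the pyranone ring 6-endo-dig, giving the O-methyl oxonium 8. Chloride then removes the methyl group by SN2 as chloromethane, which makes the closure irreversible and delivers 9 with iodine at C3. The oxygen on the other flank of the ketone is an acetate whose lone pair is tied up in the ester, so only the methyl ether oxygen can become O1, and this single choice fixes the 5-O/7,8-dimethoxy pattern. The 5-exo closure and a 5-endo attack by the 2-benzyloxy oxygen of the B ring would both place positive charge on the α-carbon next to the carbonyl and are mismatched with the polarisation of the ynone. Iodination of the one A-ring C–H should be held back by the aroyl and acetoxy groups, by 1.1 equiv of ICl and by −78 °C. No stereocentre is formed.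

**Step 7**
Reactants: 9 2-[2,3-bis(benzyloxy)phenyl]-3-iodo-7,8-dimethoxy-4-oxo-4H-chromen-5-yl acetate
Product: 11 2-[2,3-bis(benzyloxy)phenyl]-5-hydroxy-3,7,8-trimethoxy-4H-chromen-4-one, via 5-hydroxy-3-iodoflavone 10 (not isolated)
Conditions: CuI (20 mol %), 3,4,7,8-tetramethyl-1,10-phenanthroline (40 mol %), Cs2CO3 (3 equiv), MeOH–toluene, 100 °C (sealed tube); dilute acid work-up
Reagents that add atoms: methanol, CO
Why: Methanolysis of the aryl acetate is fast and gives 10 as its caesium phenoxide, whose donation into C4=O lowers the electrophilicity of C2 and should protect the pyranone from methoxide; Ullmann-type copper-catalysed C–O coupling of the vinylic C3–I bond with methanol then gives the 3-methoxy group. No alkylating agent is present, so the chelated 5-OH stays free.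

**Step 8**
Reactants: 11 2-[2,3-bis(benzyloxy)phenyl]-5-hydroxy-3,7,8-trimethoxy-4H-chromen-4-one
Product: 12 2-(2,3-dihydroxyphenyl)-5-hydroxy-3,7,8-trimethoxy-4H-chromen-4-one (target)
Conditions: H2 (1 atm), 10% Pd/C, EtOAc–MeOH, rt; work-up under argon
Reagents that add atoms: none
Why: Catalytic hydrogenolysis of two benzyl aryl ethers; the tetrasubstituted, vinylogous-ester C2=C3 bond and the chelated carbonyl should not be reduced at 1 atm and room temperature, and the methyl ethers are inert.

## Compound list

1 | 3,4,5-trimethoxyphenol | COc1cc(O)cc(OC)c1OC | starting material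
2 | 2-iodo-3,4,5-trimethoxyphenol | COc1cc(O)c(I)c(OC)c1OC | intermediate
3 | 2-iodo-3,4,5-trimethoxyphenyl acetate | COc1cc(OC(C)=O)c(I)c(OC)c1OC | intermediate
4 | 2,3-dihydroxybenzaldehyde | O=Cc1cccc(O)c1O | starting material
5 | 2,3-bis(benzyloxy)benzaldehyde | O=Cc1cccc(OCc2ccccc2)c1OCc1ccccc1 | intermediate
6 | 1,2-bis(benzyloxy)-3-ethynylbenzene | C#Cc1cccc(OCc2ccccc2)c1OCc1ccccc1 | intermediate
7 | 2-{3-[2,3-bis(benzyloxy)phenyl]prop-2-ynoyl}-3,4,5-trimethoxyphenyl acetate | COc1cc(OC(C)=O)c(C(=O)C#Cc2cccc(OCc3ccccc3)c2OCc2ccccc2)c(OC)c1OC | intermediate
8 | 5-acetoxy-2-[2,3-bis(benzyloxy)phenyl]-3-iodo-7,8-dimethoxy-1-methyl-4-oxo-4H-chromen-1-ium chloride | C[O+]1C(=C(I)C(=O)c2c(OC(C)=O)cc(OC)c(OC)c21)c1cccc(OCc2ccccc2)c1OCc1ccccc1.[Cl-] | intermediate (not isolated)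
9 | 2-[2,3-bis(benzyloxy)phenyl]-3-iodo-7,8-dimethoxy-4-oxo-4H-chromen-5-yl acetate | COc1cc(OC(C)=O)c2c(=O)c(I)c(-c3cccc(OCc4ccccc4)c3OCc3ccccc3)oc2c1OC | intermediate
10 | 2-[2,3-bis(benzyloxy)phenyl]-5-hydroxy-3-iodo-7,8-dimethoxy-4H-chromen-4-one | COc1cc(O)c2c(=O)c(I)c(-c3cccc(OCc4ccccc4)c3OCc3ccccc3)oc2c1OC | intermediate (not isolated)
11 | 2-[2,3-bis(benzyloxy)phenyl]-5-hydroxy-3,7,8-trimethoxy-4H-chromen-4-one | COc1cc(O)c2c(=O)c(OC)c(-c3cccc(OCc4ccccc4)c3OCc3ccccc3)oc2c1OC | intermediate
12 | 2-(2,3-dihydroxyphenyl)-5-hydroxy-3,7,8-trimethoxy-4H-chromen-4-one | COc1cc(O)c2c(=O)c(OC)c(-c3cccc(O)c3O)oc2c1OC | target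

## Step count and least certain steps

Total steps: 8. Longest linear sequence: 6 (steps 1, 2, 5, 6, 7, 8; the B-ring branch 3, 4, 5, 6, 7, 8 is equally long).

**Step 6 (key step).** Three things could go wrong:
- iodination of the A-ring C–H between the acetoxy and methoxy groups before the ring closes;
- participation of the 2-benzyloxy oxygen with loss of the benzyl group;
- capture of the iodonium by chloride without ring closure.

Fallback, from 7 back to 9: ring closure and iodination would be separated. Compound 7 would be treated with MgI2·OEt2 (toluene–Et2O, 60 °C), which should cleave only the methyl ether chelated to the ketone. The magnesium phenoxide would add 6-endo to the ynone (a β-iodo enone from iodide addition would converge by addition–elimination) to give 2-[2,3-bis(benzyloxy)phenyl]-7,8-dimethoxy-4-oxo-4H-chromen-5-yl acetate F1. C3 would then be metalated with the ester-tolerant amide base (TMP)2Zn·2MgCl2·2LiCl (THF, −30 °C), directed by C4=O, and quenched with I2 to give 9. Iodine would then enter as an electrophile towards a C3 carbanion and could not attack the arene.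

**Step 7.** Reductive loss of iodine is possible under copper/alkoxide conditions. Methoxide could also add at C2, with ring opening and re-closure to a ring-contracted (aurone-type) skeleton.

Fallback, from 9 back to 11: iodine–magnesium exchange with iPrMgCl·LiCl (THF, −78 °C) and trapping with B(OMe)3 would give dimethyl {5-acetoxy-2-[2,3-bis(benzyloxy)phenyl]-7,8-dimethoxy-4-oxo-4H-chromen-3-yl}boronate F2, used without isolation. Oxidation with NaOH/H2O2 at 0 °C, which also removes the acetate, would give 2-[2,3-bis(benzyloxy)phenyl]-3,5-dihydroxy-7,8-dimethoxy-4H-chromen-4-one F3. Methylation with MeI (1.1 equiv), K2CO3 in acetone should take the 3-OH and leave the chelated 5-OH, giving 11.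

**Step 5.** Oxidative addition at the di-ortho-substituted, electron-rich iodide may be slow; direct alkynylation without CO uptake and oxidative dimerisation of 6 are the competing processes.

Fallback, from 1 and 6 back to 7: the carbonyl carbon would be put on the A ring first.
- Vilsmeier–Haack formylation of 1 (POCl3, DMF) would give 6-hydroxy-2,3,4-trimethoxybenzaldehyde F4.
- Acetylation (Ac2O, pyridine) would give 2-formyl-3,4,5-trimethoxyphenyl acetate F5.
- Pinnick oxidation (NaClO2, NaH2PO4, 2-methyl-2-butene) would give 2-acetoxy-4,5,6-trimethoxybenzoic acid F6.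
- Oxalyl chloride with catalytic DMF would give 2-acetoxy-4,5,6-trimethoxybenzoyl chloride F7.
- Pd/Cu-catalysed acylative alkynylation of F7 with 6 (PdCl2(PPh3)2, CuI, Et3N, THF, rt) would give 7 without any CO-insertion step.

**Step 1.** Over-iodination at the second ortho position and oxidation of the very electron-rich phenol to a quinone are the concerns.

Fallback, from 1 back to 3: the order would be inverted. Compound 1 would first be acetylated to 3,4,5-trimethoxyphenyl acetate F8, which is harder to oxidise and still has two equivalent free positions. Iodination with NIS and catalytic TFA in MeCN would then give 3 directly.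

## Further compounds

F1 | step 6 | 2-[2,3-bis(benzyloxy)phenyl]-7,8-dimethoxy-4-oxo-4H-chromen-5-yl acetate | COc1cc(OC(C)=O)c2c(=O)cc(-c3cccc(OCc4ccccc4)c3OCc3ccccc3)oc2c1OC
F2 | step 7 | dimethyl {5-acetoxy-2-[2,3-bis(benzyloxy)phenyl]-7,8-dimethoxy-4-oxo-4H-chromen-3-yl}boronate | COB(OC)c1c(-c2cccc(OCc3ccccc3)c2OCc2ccccc2)oc2c(OC)c(OC)cc(OC(C)=O)c2c1=O
F3 | step 7 | 2-[2,3-bis(benzyloxy)phenyl]-3,5-dihydroxy-7,8-dimethoxy-4H-chromen-4-one | COc1cc(O)c2c(=O)c(O)c(-c3cccc(OCc4ccccc4)c3OCc3ccccc3)oc2c1OC
F4 | step 5 | 6-hydroxy-2,3,4-trimethoxybenzaldehyde | COc1cc(O)c(C=O)c(OC)c1OC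
F5 | step 5 | 2-formyl-3,4,5-trimethoxyphenyl acetate | COc1cc(OC(C)=O)c(C=O)c(OC)c1OC
F6 | step 5 | 2-acetoxy-4,5,6-trimethoxybenzoic acid | COc1cc(OC(C)=O)c(C(=O)O)c(OC)c1OC
F7 | step 5 | 2-acetoxy-4,5,6-trimethoxybenzoyl chloride | COc1cc(OC(C)=O)c(C(=O)Cl)c(OC)c1OC
F8 | step 1 | 3,4,5-trimethoxyphenyl acetate | COc1cc(OC(C)=O)cc(OC)c1OC
A1 | alternative 1 | 1-(2-hydroxy-3,4,6-trimethoxyphenyl)-2-methoxyethan-1-one | COCC(=O)c1c(O)c(OC)c(OC)cc1OC
A2 | alternative 1 | 2,3-bis(benzyloxy)benzoyl chloride | O=C(Cl)c1cccc(OCc2ccccc2)c1OCc1ccccc1
A3 | alternative 1 | 1-[2,3-bis(benzyloxy)phenyl]-3-(2-hydroxy-3,4,6-trimethoxyphenyl)-2-methoxypropane-1,3-dione | COC(C(=O)c1cccc(OCc2ccccc2)c1OCc1ccccc1)C(=O)c1c(O)c(OC)c(OC)cc1OC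
A4 | alternative 1 | 2-[2,3-bis(benzyloxy)phenyl]-3,5,7,8-tetramethoxy-4H-chromen-4-one | COc1cc(OC)c2c(=O)c(OC)c(-c3cccc(OCc4ccccc4)c3OCc3ccccc3)oc2c1OC
A5 | alternative 2 | 3-(benzyloxy)-2-iodo-5,6-dimethoxyphenol | COc1cc(OCc2ccccc2)c(I)c(O)c1OC
A6 | alternative 2 | 5-(benzyloxy)-2-[2,3-bis(benzyloxy)phenyl]-7,8-dimethoxy-4H-chromen-4-one | COc1cc(OCc2ccccc2)c2c(=O)cc(-c3cccc(OCc4ccccc4)c3OCc3ccccc3)oc2c1OC
A7 | alternative 3 | 2-[2,3-bis(benzyloxy)phenyl]-5-hydroxy-3,7-dimethoxy-4H-chromen-4-one | COc1cc(O)c2c(=O)c(OC)c(-c3cccc(OCc4ccccc4)c3OCc3ccccc3)oc2c1
A8 | alternative 3 | 2-[2,3-bis(benzyloxy)phenyl]-5,8-dihydroxy-3,7-dimethoxy-4H-chromen-4-one | COc1cc(O)c2c(=O)c(OC)c(-c3cccc(OCc4ccccc4)c3OCc3ccccc3)oc2c1O
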